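**Strategy.** Everything rests on cutting the bond between the aryl ipso carbon and C3 of the five-membered imide ring. The C3=C4 alkene of that ring, flanked by the C2 and C5 carbonyls, is read as a masked acetylenedicarboxylate: an arylcopper made from 4-prenyloxyphenyl bromide adds syn across dimethyl acetylenedicarboxylate and the resulting vinylcopper is benzylated in the same flask. One operation thus forms the aryl–C3 bond and the C4–benzyl bond and fixes the cis-diester geometry needed for ring closure. The precursor is an alkyne diester plus an aryl Grignard reagent; saponification to the cyclic anhydride and condensation with hydroxylamine then give the N-hydroxyimide.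

Key step: step 2

Remark on the chemistry: the target has no stereocentre; its only geometric element is the ring-locked cis C3=C4 alkene. The organometallic intermediates 6–8 are drawn as simple monomers (in solution they carry THF, SMe2 and MgBr2). Where an anhydride or diester can be attacked at either carbonyl, both converging regioisomers are listed.

**Step 1**
Reactants: 1 4-bromophenol; 2 prenyl bromide (1-bromo-3-methylbut-2-ene)
Product: 3 1-bromo-4-[(3-methylbut-2-en-1-yl)oxy]benzene
Conditions: K2CO3, acetone, reflux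
Reagents that add atoms: none
Why: Williamson ether synthesis; the phenoxide displaces the primary allylic bromide by SN2, and K2CO3 in acetone favours O- over C-alkylation.

**Step 2**
Reactants: 3 1-bromo-4-[(3-methylbut-2-en-1-yl)oxy]benzene; 4 dimethyl acetylenedicarboxylate; 5 benzyl bromide
Product: 9 dimethyl (2Z)-2-benzyl-3-{4-[(3-methylbut-2-en-1-yl)oxy]phenyl}but-2-enedioate, via arylmagnesium bromide 6 (not isolated), via arylcopper 7 (not isolated), via vinylcopper 8 (not isolated)
Conditions: Mg, THF, 50 °C; CuBr·SMe2, THF, −40 °C; 4, −78 °C; 5, HMPA, −78 °C to rt; aq NH4Cl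
Reagents that add atoms: none
Why: Transmetallation of Grignard reagent 6 with CuBr·SMe2 gives the monoorganocopper 7, which adds syn across the electron-poor triple bond of 4 at −78 °C (carbocupration, formally a conjugate addition), making the aryl–C bond and placing copper cis to the aryl group in vinylcopper 8; HMPA then activates 8 for SN2 attack on benzyl bromide with retention at the sp2 carbon. The closest known reaction type is the tandem vicinal difunctionalisation of acetylenedicarboxylates by organocopper addition and electrophilic trapping, a standard entry to 2,3-disubstituted maleates. No ring is closed and no stereocentre is created; the only stereochemical element is the alkene geometry, fixed as the cis-diester by syn addition and retentive alkylation and protected by keeping 8 cold so that isomerisation through the copper allenoate stays slow. Chemoselectivity rests on the order of addition (7 is consumed by 4 before 5 is added, so aryl–benzyl coupling is avoided) and on using a monoorganocopper in place of a Gilman cuprate, which should suppress double addition and attack on the esters or the prenyl ether.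

**Step 3**
Reactants: 9 dimethyl (2Z)-2-benzyl-3-{4-[(3-methylbut-2-en-1-yl)oxy]phenyl}but-2-enedioate
Product: 12 3-benzyl-4-{4-[(3-methylbut-2-en-1-yl)oxy]phenyl}furan-2,5-dione, via dipotassium dicarboxylate 10 (not isolated), via diacid 11 (not isolated)
Conditions: KOH, MeOH/H2O, 60 °C; then 1 M HCl, 0 °C to rt
Reagents that add atoms: potassium hydroxide, [K+].[OH-]
Why: Saponification of both methyl esters followed by acidification; the cis-diacid on a tetrasubstituted alkene should dehydrate spontaneously to the five-membered anhydride, and the prenyl ether should survive cold dilute acid.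

**Step 4**
Reactants: 12 3-benzyl-4-{4-[(3-methylbut-2-en-1-yl)oxy]phenyl}furan-2,5-dione
Product: 15 himanimide C, via hydroxamic acid 13 (not isolated), via regioisomeric hydroxamic acid 14 (not isolated)
Conditions: NH2OH·HCl, pyridine, 90 °C; aq citric acid work-up
Reagents that add atoms: hydroxylamine hydrochloride, NO.Cl
Why: Condensation of a cyclic anhydride with hydroxylamine as in the preparation of N-hydroxyphthalimide; N-acylation opens the ring at either carbonyl to 13 or 14, and both should close by thermal dehydration to the same N-hydroxyimide.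

**Compound list**
1 | 4-bromophenol | Oc1ccc(Br)cc1 | starting material
2 | prenyl bromide (1-bromo-3-methylbut-2-ene) | CC(C)=CCBr | starting material
3 | 1-bromo-4-[(3-methylbut-2-en-1-yl)oxy]benzene | CC(C)=CCOc1ccc(Br)cc1 | intermediate
4 | dimethyl acetylenedicarboxylate (dimethyl but-2-ynedioate) | COC(=O)C#CC(=O)OC | starting material
5 | benzyl bromide | BrCc1ccccc1 | starting material
6 | {4-[(3-methylbut-2-en-1-yl)oxy]phenyl}magnesium bromide | CC(C)=CCOc1ccc([Mg]Br)cc1 | intermediate
7 | {4-[(3-methylbut-2-en-1-yl)oxy]phenyl}copper | CC(C)=CCOc1ccc([Cu])cc1 | intermediate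
8 | vinylcopper: dimethyl 2-cuprio-3-{4-[(3-methylbut-2-en-1-yl)oxy]phenyl}but-2-enedioate, esters cis, copper cis to aryl (formally 2E) | COC(=O)/C(c1ccc(OCC=C(C)C)cc1)=C(/[Cu])C(=O)OC | intermediate
9 | dimethyl (2Z)-2-benzyl-3-{4-[(3-methylbut-2-en-1-yl)oxy]phenyl}but-2-enedioate | COC(=O)/C(c1ccc(OCC=C(C)C)cc1)=C(/Cc1ccccc1)C(=O)OC | intermediate
10 | dipotassium (2Z)-2-benzyl-3-{4-[(3-methylbut-2-en-1-yl)oxy]phenyl}but-2-enedioate | [K+].[K+].[O-]C(=O)/C(c1ccc(OCC=C(C)C)cc1)=C(/Cc1ccccc1)C([O-])=O | intermediate
11 | (2Z)-2-benzyl-3-{4-[(3-methylbut-2-en-1-yl)oxy]phenyl}but-2-enedioic acid | OC(=O)/C(c1ccc(OCC=C(C)C)cc1)=C(/Cc1ccccc1)C(O)=O | intermediate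
12 | 3-benzyl-4-{4-[(3-methylbut-2-en-1-yl)oxy]phenyl}furan-2,5-dione | CC(C)=CCOc1ccc(C2=C(Cc3ccccc3)C(=O)OC2=O)cc1 | intermediate
13 | (2Z)-2-benzyl-4-(hydroxyamino)-3-{4-[(3-methylbut-2-en-1-yl)oxy]phenyl}-4-oxobut-2-enoic acid | ONC(=O)/C(c1ccc(OCC=C(C)C)cc1)=C(/Cc1ccccc1)C(O)=O | intermediate
14 | (2Z)-3-benzyl-4-(hydroxyamino)-2-{4-[(3-methylbut-2-en-1-yl)oxy]phenyl}-4-oxobut-2-enoic acid | OC(=O)/C(c1ccc(OCC=C(C)C)cc1)=C(/Cc1ccccc1)C(=O)NO | intermediate
15 | himanimide C, 3-benzyl-1-hydroxy-4-{4-[(3-methylbut-2-en-1-yl)oxy]phenyl}-1H-pyrrole-2,5-dione | CC(C)=CCOc1ccc(C2=C(Cc3ccccc3)C(=O)N(O)C2=O)cc1 | target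

**Total step count:** 4
**Longest linear sequence:** 4 steps (steps 1 to 4)

**Steps most likely to fail**

Step 2. The C-benzylation of the diester-stabilised vinylcopper may be sluggish, so that protonation on work-up and cis/trans scrambling through the copper allenoate compete. The fallback sets out from 3 and follows step 2 through 6, 7 and 8. The cold vinylcopper is then quenched with iodine (I2, THF, −78 °C) to give dimethyl (2E)-2-iodo-3-{4-[(3-methylbut-2-en-1-yl)oxy]phenyl}but-2-enedioate F1 (esters cis). Negishi coupling of this vinyl iodide with benzylzinc bromide (BnZnBr, catalytic Pd(PPh3)4, a zerovalent palladium complex, THF, rt) should proceed with retention and comes back to the route at 9.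

Step 4. The dehydrative ring closure may stall at the ring-opened hydroxamic acids, which can revert to anhydride on work-up, and the free N-hydroxy group may be O-acylated by unreacted anhydride. The fallback sets out from 12 and uses an O-protected hydroxylamine. Condensation with O-(oxan-2-yl)hydroxylamine (Et3N, toluene, 90 °C) should pass through (2Z)-2-benzyl-3-{4-[(3-methylbut-2-en-1-yl)oxy]phenyl}-4-[(oxan-2-yloxy)amino]-4-oxobut-2-enoic acid F2 and its regioisomer (2Z)-3-benzyl-2-{4-[(3-methylbut-2-en-1-yl)oxy]phenyl}-4-[(oxan-2-yloxy)amino]-4-oxobut-2-enoic acid F3. Both should close to 3-benzyl-4-{4-[(3-methylbut-2-en-1-yl)oxy]phenyl}-1-(oxan-2-yloxy)-1H-pyrrole-2,5-dione F4 (racemic at the acetal carbon). Mild acetal cleavage (PPTS, MeOH, 40 °C), which the prenyl ether should tolerate, comes back to the route at 15.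

Step 3. Hydrolysis of the second, hindered ester may be incomplete, or the prenyl group may be lost under acid during acidification. The fallback sets out from 9 and bypasses the anhydride. Treatment with NH2OH·HCl and KOH in MeOH (0 °C to rt) should convert one ester into a hydroxamic acid, giving methyl (2Z)-2-benzyl-4-(hydroxyamino)-3-{4-[(3-methylbut-2-en-1-yl)oxy]phenyl}-4-oxobut-2-enoate F5 or its regioisomer methyl (2Z)-3-benzyl-4-(hydroxyamino)-2-{4-[(3-methylbut-2-en-1-yl)oxy]phenyl}-4-oxobut-2-enoate F6. The hydroxamate nitrogen of either should close onto the neighbouring ester, as in the preparation of N-hydroxyphthalimide from a phthalate diester. Acidification with AcOH comes back to the route at 15.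

**Further compounds**
F1 | step 2 | dimethyl (2E)-2-iodo-3-{4-[(3-methylbut-2-en-1-yl)oxy]phenyl}but-2-enedioate (esters cis) | COC(=O)/C(c1ccc(OCC=C(C)C)cc1)=C(/I)C(=O)OC
F2 | step 4 | (2Z)-2-benzyl-3-{4-[(3-methylbut-2-en-1-yl)oxy]phenyl}-4-[(oxan-2-yloxy)amino]-4-oxobut-2-enoic acid (racemic) | O=C(NOC1CCCCO1)/C(c1ccc(OCC=C(C)C)cc1)=C(/Cc1ccccc1)C(O)=O
F3 | step 4 | (2Z)-3-benzyl-2-{4-[(3-methylbut-2-en-1-yl)oxy]phenyl}-4-[(oxan-2-yloxy)amino]-4-oxobut-2-enoic acid (racemic) | OC(=O)/C(c1ccc(OCC=C(C)C)cc1)=C(/Cc1ccccc1)C(=O)NOC1CCCCO1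
F4 | step 4 | 3-benzyl-4-{4-[(3-methylbut-2-en-1-yl)oxy]phenyl}-1-(oxan-2-yloxy)-1H-pyrrole-2,5-dione (racemic) | CC(C)=CCOc1ccc(C2=C(Cc3ccccc3)C(=O)N(OC3CCCCO3)C2=O)cc1
F5 | step 3 | methyl (2Z)-2-benzyl-4-(hydroxyamino)-3-{4-[(3-methylbut-2-en-1-yl)oxy]phenyl}-4-oxobut-2-enoate | ONC(=O)/C(c1ccc(OCC=C(C)C)cc1)=C(/Cc1ccccc1)C(=O)OC
F6 | step 3 | methyl (2Z)-3-benzyl-4-(hydroxyamino)-2-{4-[(3-methylbut-2-en-1-yl)oxy]phenyl}-4-oxobut-2-enoate | COC(=O)/C(c1ccc(OCC=C(C)C)cc1)=C(/Cc1ccccc1)C(=O)NO
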